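The top flavan unit is built de novo; the middle and bottom units come from (−)-epicatechin. Ring C of the top unit is cut at O1–C2 and C4a–C4: ring A becomes 3,5-bis(benzyloxy)phenol, whose phenolic oxygen and ortho carbon form a 1,3-C,O-bisnucleophile, and C2–C3–C4 becomes a cis-epoxy aldehyde carrying ring B, electrophilic at the aldehyde carbon (C4) and at the benzylic epoxide carbon (C2). A titanium-templated formal [3+3] annulation (ortho-hydroxyalkylation, then 6-endo epoxide opening with inversion) closes ring C in one operation as a 2,3-cis-flavan-3,4-diol. Its C4 hydroxyl is then ionised and the cation captured by C8 of a bromine-blocked (4β→6) dimer; hydrogenolysis completes the synthesis.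

Key step: step 10

Assumption: C4 of compounds 15 and 16 should form as an epimer mixture and is written without configuration; step 11 ionises this carbon, so both epimers converge. Flavan numbering (O1, C2, C3, C4, C4a, C5–C8, C8a; rings A, B, C) is used for each unit, and α/β descriptors follow proanthocyanidin usage.

Step 1
Reactants: 1 (−)-epicatechin
Product: 2 5,7,3',4'-tetra-O-benzyl-(−)-epicatechin
Conditions: BnBr (4.4 equiv), K2CO3, DMF, 0 → 25 °C, N2
Reagents that add atoms: benzyl bromide, BrCc1ccccc1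
Why: Williamson etherification: the four phenols are alkylated under carbonate conditions while the secondary C3 alcohol is not deprotonated, and no stereocentre is touched.

Step 2
Reactants: 2 5,7,3',4'-tetra-O-benzyl-(−)-epicatechin
Product: 3 8-bromo-5,7,3',4'-tetra-O-benzyl-(−)-epicatechin
Conditions: NBS (1.0 equiv), CH2Cl2, −78 → 25 °C
Reagents that add atoms: N-bromosuccinimide, O=C1CCC(=O)N1Br
Why: Electrophilic aromatic bromination: in 5,7-di-O-alkyl flavans C8 of ring A is the most reactive and least hindered carbon, so one equivalent of NBS should give the 8-bromide.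

Step 3
Reactants: 2 5,7,3',4'-tetra-O-benzyl-(−)-epicatechin
Product: 4 4β-(2-ethoxyethoxy)-5,7,3',4'-tetra-O-benzyl-(−)-epicatechin
Conditions: DDQ (2 equiv), 2-ethoxyethanol (excess), CH2Cl2, 25 °C
Reagents that add atoms: 2-ethoxyethanol, CCOCCO
Why: Benzylic oxidation with DDQ: hydride abstraction from C4 gives a cation stabilised by the 5,7-dialkoxy ring A, which the alcohol traps on the face trans to the 3-OH to set C4 as the 4β-ether.

Step 4
Reactants: 4 4β-(2-ethoxyethoxy)-5,7,3',4'-tetra-O-benzyl-(−)-epicatechin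
Product: 5 8-iodo-4β-(2-ethoxyethoxy)-5,7,3',4'-tetra-O-benzyl-(−)-epicatechin
Conditions: NIS (1.05 equiv), CH2Cl2, −20 → 0 °C, dark
Reagents that add atoms: N-iodosuccinimide, O=C1CCC(=O)N1I
Why: Electrophilic aromatic iodination with the same C8 selectivity as in step 2; the iodine caps the only strongly nucleophilic carbon of the future electrophile.

Step 5
Reactants: 5 8-iodo-4β-(2-ethoxyethoxy)-5,7,3',4'-tetra-O-benzyl-(−)-epicatechin; 3 8-bromo-5,7,3',4'-tetra-O-benzyl-(−)-epicatechin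
Product: 6 [8-iodo-5,7,3',4'-tetra-O-benzylepicatechin]-(4β→6)-[8-bromo-5,7,3',4'-tetra-O-benzylepicatechin]
Conditions: 3 (2.5 equiv), TMSOTf (0.2 equiv), CH2Cl2, −78 → −40 °C; Et3N quench
Reagents that add atoms: none
Why: Lewis-acid Friedel–Crafts coupling of a 4-alkoxyflavan under halogen capping: with C8 blocked in both partners the C4 cation from 5 can only be captured by C6 of 3, trans to the 3-OH, which sets the new C4 stereocentre as 4β.

Step 6
Reactants: 6 [8-iodo-5,7,3',4'-tetra-O-benzylepicatechin]-(4β→6)-[8-bromo-5,7,3',4'-tetra-O-benzylepicatechin]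
Product: 8 [5,7,3',4'-tetra-O-benzylepicatechin]-(4β→6)-[8-bromo-5,7,3',4'-tetra-O-benzylepicatechin], via arylmagnesium chloride 7 (not isolated)
Conditions: i-PrMgCl·LiCl (3.3 equiv), THF, −20 → 0 °C; aq NH4Cl
Reagents that add atoms: none
Why: Iodine–magnesium exchange: after deprotonation of the two alcohols the aryl iodide exchanges far faster than the electron-rich aryl bromide, and protonation frees C8 of the upper unit while the lower 8-bromide stays as a block.

Step 7
Reactants: 9 3,4-bis(benzyloxy)benzaldehyde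
Product: 10 ethyl (Z)-3-[3,4-bis(benzyloxy)phenyl]prop-2-enoate
Conditions: (PhO)2P(O)CH2CO2Et, NaH, THF, −78 → 0 °C
Reagents that add atoms: ethyl 2-(diphenoxyphosphoryl)acetate, CCOC(=O)CP(=O)(Oc1ccccc1)Oc1ccccc1
Why: Ando-type Horner–Wadsworth–Emmons olefination: the diaryl phosphonate eliminates fast and irreversibly from the syn adduct, which should give the (Z)-cinnamate.

Step 8
Reactants: 10 ethyl (Z)-3-[3,4-bis(benzyloxy)phenyl]prop-2-enoate
Product: 11 ethyl (2S,3S)-3-[3,4-bis(benzyloxy)phenyl]oxirane-2-carboxylate (cis)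
Conditions: (S,S)-(salen)MnCl (6 mol %; salen = N,N'-bis(3,5-di-tert-butylsalicylidene)-trans-cyclohexane-1,2-diamine dianion), 4-phenylpyridine N-oxide (0.25 equiv), aq NaOCl (pH 11.3), CH2Cl2, 0–4 °C
Reagents that add atoms: sodium hypochlorite, [Na+].[O-]Cl
Why: Jacobsen–Katsuki epoxidation: the chiral manganese salen oxo species transfers oxygen to one face of the cis, aryl-conjugated alkene, setting both epoxide carbons as (2S,3S); cis-cinnamate esters, including p-alkoxy ones, are established substrates.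

Step 9
Reactants: 11 ethyl (2S,3S)-3-[3,4-bis(benzyloxy)phenyl]oxirane-2-carboxylate
Product: 12 (2S,3S)-3-[3,4-bis(benzyloxy)phenyl]oxirane-2-carbaldehyde (cis)
Conditions: i-Bu2AlH (1.05 equiv), CH2Cl2, −78 °C; MeOH, then aq Rochelle salt, cold
Reagents that add atoms: none
Why: Partial ester reduction with i-Bu2AlH: at −78 °C the tetrahedral aluminium hemiacetal, stabilised by chelation to the epoxide oxygen, persists until the quench and collapses to the aldehyde without touching the epoxide stereocentres.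

Step 10
Reactants: 12 (2S,3S)-3-[3,4-bis(benzyloxy)phenyl]oxirane-2-carbaldehyde; 13 3,5-bis(benzyloxy)phenol
Product: 16 (2R,3R)-5,7-bis(benzyloxy)-2-[3,4-bis(benzyloxy)phenyl]chromane-3,4-diol (2,3-cis; C4 epimers; 5,7,3',4'-tetra-O-benzyl-4-hydroxyepicatechin), via aryloxytitanium triisopropoxide 14 (not isolated), via titanium-bound epoxy carbinol 15 (not isolated)
Conditions: 13 (1.2 equiv), Ti(OiPr)4 (1.2 equiv), toluene, 25 °C, then concentrate (removes i-PrOH); CH2Cl2, 4 Å MS, add 12 at −20 °C, then 25 °C; aq tartaric acid work-up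
Reagents that add atoms: none
Why: Proposed new method: the aryloxytitanium triisopropoxide 14 attacks the titanium-bound aldehyde of 12 through its ortho carbon in a six-membered chelate (C4a–C4), and the product, a titanium alkoxide of a 2,3-epoxy alcohol (15), has its epoxide activated at the carbon remote from the carbinol, where the phenolic oxygen attacks the benzylic C2 from the rear (O1–C2). The closest known reaction types are the ortho-specific hydroxyalkylation of titanium and magnesium phenoxides with alpha-oxygenated aldehydes, the Ti(OiPr)4-mediated opening of 2,3-epoxy alcohols at the remote carbon, and the phenol–aryl epoxide cyclisation used for flavan-3-ols; their merger on an epoxy aldehyde is the new element. Ring C closes in the 6-endo-tet mode at the epoxide, preferred over 5-exo because C2 is benzylic to the electron-rich ring B and because the titanium chelate exposes the remote carbon. C3 keeps the configuration of the epoxide, C2 is set by inversion at the cis-epoxide carbon (hence the 2,3-cis, 2R,3R arrangement), and C4 forms as an epimer mixture that step 11 erases. The step needs ortho- rather than para-attack on the phenol and a single annulation, both secured by the metal template, which is lost once O1 is an ether, and it needs SN2 character at C2, which the weak, halide-free Lewis acid and low temperature are meant to secure.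

Step 11
Reactants: 16 (2R,3R)-5,7-bis(benzyloxy)-2-[3,4-bis(benzyloxy)phenyl]chromane-3,4-diol; 8 [5,7,3',4'-tetra-O-benzylepicatechin]-(4β→6)-[8-bromo-5,7,3',4'-tetra-O-benzylepicatechin]
Product: 17 [5,7,3',4'-tetra-O-benzylepicatechin]-(4β→8)-[5,7,3',4'-tetra-O-benzylepicatechin]-(4β→6)-[8-bromo-5,7,3',4'-tetra-O-benzylepicatechin]
Conditions: 8 (1.5 equiv), TMSOTf (0.3 equiv), 4 Å MS, CH2Cl2, −78 → −40 °C, slow addition of 16; Et3N quench
Reagents that add atoms: none
Why: Lewis-acid Friedel–Crafts coupling of a flavan-3,4-diol with a flavan nucleophile: ionisation of the C4 hydroxyl gives the ring A-stabilised cation, which the most nucleophilic free carbon of 8 (C8 of the upper unit; its C6 is flanked by two benzyloxy groups and the lower C8 carries bromine) should capture trans to the 3-OH, setting C4 of the top unit as 4β.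

Step 12
Reactants: 17 [5,7,3',4'-tetra-O-benzylepicatechin]-(4β→8)-[5,7,3',4'-tetra-O-benzylepicatechin]-(4β→6)-[8-bromo-5,7,3',4'-tetra-O-benzylepicatechin]
Product: 18 epicatechin-(4β→8)-epicatechin-(4β→6)-epicatechin (target)
Conditions: H2 (1 atm), Pd(OH)2/C, Et3N (3 equiv), THF/MeOH/H2O, 25 °C; Sephadex LH-20
Reagents that add atoms: none
Why: Catalytic hydrogenolysis: Pd(OH)2/C under hydrogen cleaves the twelve benzyl ethers and the aryl C–Br bond in one operation, with Et3N buffering the HBr so that the acid-labile interflavan bonds and all stereocentres stay untouched.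

Compound list

1 | (−)-epicatechin, (2R,3R) | Oc1cc(O)c2c(c1)O[C@H](c1ccc(O)c(O)c1)[C@H](O)C2 | starting material
2 | 5,7,3',4'-tetra-O-benzyl-(−)-epicatechin | C(c9ccccc9)Oc1cc(OCc9ccccc9)c2c(c1)O[C@H](c1ccc(OCc9ccccc9)c(OCc9ccccc9)c1)[C@H](O)C2 | intermediate
3 | 8-bromo-5,7,3',4'-tetra-O-benzyl-(−)-epicatechin | C(c9ccccc9)Oc1cc(OCc9ccccc9)c2c(c1Br)O[C@H](c1ccc(OCc9ccccc9)c(OCc9ccccc9)c1)[C@H](O)C2 | intermediate
4 | 4β-(2-ethoxyethoxy)-5,7,3',4'-tetra-O-benzyl-(−)-epicatechin | C(c9ccccc9)Oc1cc(OCc9ccccc9)c2c(c1)O[C@H](c1ccc(OCc9ccccc9)c(OCc9ccccc9)c1)[C@H](O)[C@H]2OCCOCC | intermediate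
5 | 8-iodo-4β-(2-ethoxyethoxy)-5,7,3',4'-tetra-O-benzyl-(−)-epicatechin | C(c9ccccc9)Oc1cc(OCc9ccccc9)c2c(c1I)O[C@H](c1ccc(OCc9ccccc9)c(OCc9ccccc9)c1)[C@H](O)[C@H]2OCCOCC | intermediate
6 | [8-iodo-5,7,3',4'-tetra-O-benzylepicatechin]-(4β→6)-[8-bromo-5,7,3',4'-tetra-O-benzylepicatechin] | Ic1c(OCc9ccccc9)cc(OCc9ccccc9)c2c1O[C@H](c1ccc(OCc9ccccc9)c(OCc9ccccc9)c1)[C@H](O)[C@H]2c1c(OCc9ccccc9)c(Br)c2c(c1OCc9ccccc9)C[C@@H](O)[C@@H](c1ccc(OCc9ccccc9)c(OCc9ccccc9)c1)O2 | intermediate
7 | arylmagnesium chloride of 6 (C8–MgCl on the upper unit, both 3-OH as chloromagnesium alkoxides) | Cl[Mg]c1c(OCc9ccccc9)cc(OCc9ccccc9)c2c1O[C@H](c1ccc(OCc9ccccc9)c(OCc9ccccc9)c1)[C@H](O[Mg]Cl)[C@H]2c1c(OCc9ccccc9)c(Br)c2c(c1OCc9ccccc9)C[C@@H](O[Mg]Cl)[C@@H](c1ccc(OCc9ccccc9)c(OCc9ccccc9)c1)O2 | intermediate (not isolated)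
8 | [5,7,3',4'-tetra-O-benzylepicatechin]-(4β→6)-[8-bromo-5,7,3',4'-tetra-O-benzylepicatechin] | c1c(OCc9ccccc9)cc(OCc9ccccc9)c2c1O[C@H](c1ccc(OCc9ccccc9)c(OCc9ccccc9)c1)[C@H](O)[C@H]2c1c(OCc9ccccc9)c(Br)c2c(c1OCc9ccccc9)C[C@@H](O)[C@@H](c1ccc(OCc9ccccc9)c(OCc9ccccc9)c1)O2 | intermediate
9 | 3,4-bis(benzyloxy)benzaldehyde | O=Cc1ccc(OCc2ccccc2)c(OCc2ccccc2)c1 | starting material
10 | ethyl (Z)-3-[3,4-bis(benzyloxy)phenyl]prop-2-enoate | CCOC(=O)/C=C\c1ccc(OCc2ccccc2)c(OCc2ccccc2)c1 | intermediate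
11 | ethyl (2S,3S)-3-[3,4-bis(benzyloxy)phenyl]oxirane-2-carboxylate (cis) | CCOC(=O)[C@H]1O[C@H]1c1ccc(OCc2ccccc2)c(OCc2ccccc2)c1 | intermediate
12 | (2S,3S)-3-[3,4-bis(benzyloxy)phenyl]oxirane-2-carbaldehyde (cis) | O=C[C@H]1O[C@H]1c1ccc(OCc2ccccc2)c(OCc2ccccc2)c1 | intermediate
13 | 3,5-bis(benzyloxy)phenol | Oc1cc(OCc2ccccc2)cc(OCc2ccccc2)c1 | starting material
14 | [3,5-bis(benzyloxy)phenoxy]titanium triisopropoxide | CC(C)O[Ti](OC(C)C)(OC(C)C)Oc1cc(OCc2ccccc2)cc(OCc2ccccc2)c1 | intermediate (not isolated)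
15 | titanium-bound epoxy carbinol, written as the free phenol–alcohol: 3,5-bis(benzyloxy)-2-{hydroxy[cis-3-(3,4-bis(benzyloxy)phenyl)oxiran-2-yl]methyl}phenol, epoxide configuration as in 12, carbinol epimers | Oc1cc(OCc2ccccc2)cc(OCc2ccccc2)c1C(O)[C@H]1O[C@H]1c1ccc(OCc2ccccc2)c(OCc2ccccc2)c1 | intermediate (not isolated)
16 | (2R,3R)-5,7-bis(benzyloxy)-2-[3,4-bis(benzyloxy)phenyl]chromane-3,4-diol (2,3-cis; C4 epimers) | C(c9ccccc9)Oc1cc(OCc9ccccc9)c2c(c1)O[C@H](c1ccc(OCc9ccccc9)c(OCc9ccccc9)c1)[C@H](O)C2O | intermediate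
17 | [5,7,3',4'-tetra-O-benzylepicatechin]-(4β→8)-[5,7,3',4'-tetra-O-benzylepicatechin]-(4β→6)-[8-bromo-5,7,3',4'-tetra-O-benzylepicatechin] | C(c9ccccc9)Oc1cc(OCc9ccccc9)c2c(c1)O[C@H](c1ccc(OCc9ccccc9)c(OCc9ccccc9)c1)[C@H](O)[C@H]2c1c(OCc9ccccc9)cc(OCc9ccccc9)c2c1O[C@H](c1ccc(OCc9ccccc9)c(OCc9ccccc9)c1)[C@H](O)[C@H]2c1c(OCc9ccccc9)c(Br)c2c(c1OCc9ccccc9)C[C@@H](O)[C@@H](c1ccc(OCc9ccccc9)c(OCc9ccccc9)c1)O2 | intermediate
18 | epicatechin-(4β→8)-epicatechin-(4β→6)-epicatechin (CNP0178679.3) | Oc1cc(O)c2c(c1)O[C@H](c1ccc(O)c(O)c1)[C@H](O)[C@H]2c1c(O)cc(O)c2c1O[C@H](c1ccc(O)c(O)c1)[C@H](O)[C@H]2c1c(O)cc2c(c1O)C[C@@H](O)[C@@H](c1ccc(O)c(O)c1)O2 | target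

Total step count: 12. Longest linear sequence: 7 steps (steps 1, 3, 4, 5, 6, 11, 12).

Steps most likely to fail

1. Step 10 (key step, proposed new method). What may go wrong: ionisation of the electron-rich benzylic epoxide carbon instead of rear-side attack (loss of the 2,3-cis relationship or rearrangement to a carbonyl compound), competing 5-exo opening, or further reaction of the easily ionised C4 carbinol with a second phenoxide. Fallback with known chemistry: the top unit is taken from the chiral pool instead of being built. The fallback sets out from compound 4, already made in step 3, which is a standard C4 electrophile of exactly the same protected top unit. Its TMSOTf-catalysed condensation with 8 (CH2Cl2, −78 °C) should give 17 directly, where the route is rejoined before step 12. This gives up the de novo closure of ring C and makes no new compound (F0).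

2. Step 11. What may go wrong: self-condensation of the uncapped electrophile through its own free C8 in competition with capture by the hindered dimer, and acid-induced scrambling of the existing interflavan bond during a slow coupling. Fallback: a halogen-capped electrophile used in equimolar amount. The fallback sets out from 16, which is brominated at C8 (NBS, CH2Cl2, −78 °C) to 8-bromo-5,7,3',4'-tetra-O-benzyl-4-hydroxyepicatechin F1. F1 cannot act as a nucleophile, so it is condensed 1:1 with 8 under the conditions of step 11 to give the dibromo protected trimer F2. Hydrogenolysis under the conditions of step 12 removes both bromines and all benzyl groups, and the route is rejoined at the target 18.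

3. Step 5. What may go wrong: acid-promoted loss or migration of the iodine cap from the very electron-rich ring A, and slow attack at the deactivated, doubly flanked C6 that lets the cation decompose. Fallback: the halogen roles are exchanged, so that the cap is the acid-stable bromine and the permanent block is chlorine. The fallback sets out from 4 and 2. Compound 4 is brominated (NBS, CH2Cl2, −78 °C) to 8-bromo-4β-(2-ethoxyethoxy)-5,7,3',4'-tetra-O-benzylepicatechin F3, and 2 is chlorinated (N-chlorosuccinimide, CH2Cl2, 0 °C) to 8-chloro-5,7,3',4'-tetra-O-benzylepicatechin F4. TMSOTf coupling as in step 5 gives the bromo/chloro dimer F5. Bromine–lithium exchange (n-BuLi, 3.2 equiv, THF, −78 °C; aq NH4Cl) leaves the aryl chloride and gives the chloro-blocked dimer F6. Coupling with 16 as in step 11 gives the chloro protected trimer F7, and hydrogenolysis as in step 12 (Pd(OH)2/C, H2, Et3N) removes the benzyl groups and the chlorine; the route is rejoined at the target 18.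

Further compounds

F0 | step 10 | none | none
F1 | step 11 | 8-bromo-5,7,3',4'-tetra-O-benzyl-4-hydroxyepicatechin (C4 epimers) | C(c9ccccc9)Oc1cc(OCc9ccccc9)c2c(c1Br)O[C@H](c1ccc(OCc9ccccc9)c(OCc9ccccc9)c1)[C@H](O)C2O
F2 | step 11 | [8-bromo-5,7,3',4'-tetra-O-benzylepicatechin]-(4β→8)-[5,7,3',4'-tetra-O-benzylepicatechin]-(4β→6)-[8-bromo-5,7,3',4'-tetra-O-benzylepicatechin] | C(c9ccccc9)Oc1cc(OCc9ccccc9)c2c(c1Br)O[C@H](c1ccc(OCc9ccccc9)c(OCc9ccccc9)c1)[C@H](O)[C@H]2c1c(OCc9ccccc9)cc(OCc9ccccc9)c2c1O[C@H](c1ccc(OCc9ccccc9)c(OCc9ccccc9)c1)[C@H](O)[C@H]2c1c(OCc9ccccc9)c(Br)c2c(c1OCc9ccccc9)C[C@@H](O)[C@@H](c1ccc(OCc9ccccc9)c(OCc9ccccc9)c1)O2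
F3 | step 5 | 8-bromo-4β-(2-ethoxyethoxy)-5,7,3',4'-tetra-O-benzylepicatechin | C(c9ccccc9)Oc1cc(OCc9ccccc9)c2c(c1Br)O[C@H](c1ccc(OCc9ccccc9)c(OCc9ccccc9)c1)[C@H](O)[C@H]2OCCOCC
F4 | step 5 | 8-chloro-5,7,3',4'-tetra-O-benzylepicatechin | C(c9ccccc9)Oc1cc(OCc9ccccc9)c2c(c1Cl)O[C@H](c1ccc(OCc9ccccc9)c(OCc9ccccc9)c1)[C@H](O)C2
F5 | step 5 | [8-bromo-5,7,3',4'-tetra-O-benzylepicatechin]-(4β→6)-[8-chloro-5,7,3',4'-tetra-O-benzylepicatechin] | Brc1c(OCc9ccccc9)cc(OCc9ccccc9)c2c1O[C@H](c1ccc(OCc9ccccc9)c(OCc9ccccc9)c1)[C@H](O)[C@H]2c1c(OCc9ccccc9)c(Cl)c2c(c1OCc9ccccc9)C[C@@H](O)[C@@H](c1ccc(OCc9ccccc9)c(OCc9ccccc9)c1)O2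
F6 | step 5 | [5,7,3',4'-tetra-O-benzylepicatechin]-(4β→6)-[8-chloro-5,7,3',4'-tetra-O-benzylepicatechin] | c1c(OCc9ccccc9)cc(OCc9ccccc9)c2c1O[C@H](c1ccc(OCc9ccccc9)c(OCc9ccccc9)c1)[C@H](O)[C@H]2c1c(OCc9ccccc9)c(Cl)c2c(c1OCc9ccccc9)C[C@@H](O)[C@@H](c1ccc(OCc9ccccc9)c(OCc9ccccc9)c1)O2
F7 | step 5 | [5,7,3',4'-tetra-O-benzylepicatechin]-(4β→8)-[5,7,3',4'-tetra-O-benzylepicatechin]-(4β→6)-[8-chloro-5,7,3',4'-tetra-O-benzylepicatechin] | C(c9ccccc9)Oc1cc(OCc9ccccc9)c2c(c1)O[C@H](c1ccc(OCc9ccccc9)c(OCc9ccccc9)c1)[C@H](O)[C@H]2c1c(OCc9ccccc9)cc(OCc9ccccc9)c2c1O[C@H](c1ccc(OCc9ccccc9)c(OCc9ccccc9)c1)[C@H](O)[C@H]2c1c(OCc9ccccc9)c(Cl)c2c(c1OCc9ccccc9)C[C@@H](O)[C@@H](c1ccc(OCc9ccccc9)c(OCc9ccccc9)c1)O2
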